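**Abbreviations:** TBS = tert-butyldimethylsilyl, TMS = trimethylsilyl. Germacrane numbering is used for the target: C3 bears the isobutyrate, C4=C5–C6–O–C15(=O) is the bridging butenolide, C7/C8/C11–C13 form the α-methylene lactone, and C9=C10 carries C14H2OH.

## Retrosynthetic overview

1. Final desilylation; before it the ten-membered ring is closed last, by ring-closing metathesis at C9=C10 (ring-cis alkene) on a seco bis-lactone that already holds all four stereocentres.
2. The C11=C13 methylene comes from an aminomethyl group. The key C6–C7 bond comes from a vinylogous Mukaiyama–Michael addition in which a 3-substituted 2-silyloxyfuran attacks the β-carbon of (R)-5-propenylbutenolide; the furan loses its aromaticity and becomes the bridging butenolide, and C6 and C7 are set.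
3. The silyloxyfuran comes from an (S)-3-furyl carbinol by C2 lithiation and oxidation. The carbinol is built from 3-furoic acid, MeLi and a 2-(silyloxymethyl)allyl bromide, with C3 set by asymmetric transfer hydrogenation.
4. The acceptor butenolide (C8) comes from crotonaldehyde and methyl propiolate by asymmetric alkynylation, Lindlar reduction and lactonisation.
5. Ring order: acceptor lactone, then the furan-derived butenolide, then the carbocycle.

Assumption: (S,S)-ProPhenol/Me2Zn is taken to give the (R)-carbinol in step 7 (the (R,R)-ligand gives the antipode); the sense is confirmed by Mosher ester analysis before going on.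

## Route

Step 1
Reactants: 1 2-methylidenepropane-1,3-diol
Product: 3 2-[(TBS-oxy)methyl]prop-2-en-1-ol, via sodium monoalkoxide 2 (not isolated)
Conditions: NaH (1.0 equiv), THF, 0 °C → rt; TBSCl (1.0 equiv), rt
Reagents that add atoms: tert-butyldimethylsilyl chloride, CC(C)(C)[Si](C)(C)Cl
Why: Monosilylation of a symmetric diol through its sparingly soluble monosodium alkoxide (O-silylation), which stops cleanly at the mono-ether; no stereocentre.

Step 2
Reactants: 3 2-[(TBS-oxy)methyl]prop-2-en-1-ol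
Product: 4 {[2-(bromomethyl)prop-2-en-1-yl]oxy}(tert-butyl)dimethylsilane
Conditions: CBr4, PPh3, CH2Cl2, 0 °C
Reagents that add atoms: carbon tetrabromide, BrC(Br)(Br)Br
Why: Appel bromination of a primary allylic alcohol under neutral conditions that leave the silyl ether intact.

Step 3
Reactants: 5 furan-3-carboxylic acid
Product: 7 1-(furan-3-yl)ethan-1-one, via dilithium gem-diolate 6 (not isolated)
Conditions: MeLi (2.2 equiv), Et2O, 0 °C → rt; inverse quench into cold 1 M HCl
Reagents that add atoms: methyllithium, [Li]C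
Why: Addition of MeLi to the lithium carboxylate gives a stable gem-diolate that releases the methyl ketone only on quench (carboxylic acid to methyl ketone).

Step 4
Reactants: 7 1-(furan-3-yl)ethan-1-one; 4 {[2-(bromomethyl)prop-2-en-1-yl]oxy}(tert-butyl)dimethylsilane
Product: 9 1-(furan-3-yl)-4-[(TBS-oxy)methyl]pent-4-en-1-one, via lithium enolate 8 (not isolated)
Conditions: LDA (1.1 equiv), THF, −78 °C; then 4 (0.9 equiv), DMPU, −78 → −20 °C
Reagents that add atoms: none
Why: Kinetic enolate C-alkylation with a reactive allylic bromide forms C1–C2 (SN2 and SN2′ give the same product); the enolate is kept in excess to suppress dialkylation.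

Step 5
Reactants: 9 1-(furan-3-yl)-4-[(TBS-oxy)methyl]pent-4-en-1-one
Product: 10 (1S)-1-(furan-3-yl)-4-[(TBS-oxy)methyl]pent-4-en-1-ol
Conditions: RuCl(p-cymene)[(S,S)-TsDPEN] (1 mol%), HCO2H–Et3N (5:2), CH2Cl2, 30 °C
Reagents that add atoms: none
Why: Noyori asymmetric transfer hydrogenation of a heteroaryl alkyl ketone; the furyl ring takes the aryl position in the CH/π-controlled transition state, so the (S,S)-catalyst gives the (S)-carbinol (C3) and the isolated alkene is untouched.

Step 6
Reactants: 10 (1S)-1-(furan-3-yl)-4-[(TBS-oxy)methyl]pent-4-en-1-ol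
Product: 13 3-{(1S)-1-hydroxy-4-[(TBS-oxy)methyl]pent-4-en-1-yl}furan-2(5H)-one, via C2-lithiated dianion 11 (not isolated), via lithium furylborate 12 (not isolated)
Conditions: n-BuLi (2.3 equiv), THF, −78 → 0 °C; B(OMe)3, −78 °C → rt; AcOH, 30% H2O2, 0 °C
Reagents that add atoms: hydrogen peroxide, OO
Why: Alkoxide-directed ortho-lithiation at furan C2, borylation and peroxide oxidation give the 2-hydroxyfuran, which tautomerises to the conjugated butenolide; the oxidation is kept acidic to avoid retro-aldol, and C3 is not touched.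

Step 7
Reactants: 14 (2E)-but-2-enal; 15 methyl prop-2-ynoate
Product: 16 methyl (4R,5E)-4-hydroxyhept-5-en-2-ynoate
Conditions: (S,S)-ProPhenol (10 mol%), Me2Zn (3 equiv), toluene, 4 °C; aq. NH4Cl
Reagents that add atoms: none
Why: Zn–ProPhenol-catalysed asymmetric alkynylation of an enal; the dinuclear zinc catalyst delivers the zinc propiolate to one carbonyl face and sets C8 as R.

Step 8
Reactants: 16 methyl (4R,5E)-4-hydroxyhept-5-en-2-ynoate
Product: 18 (5R)-5-[(1E)-prop-1-en-1-yl]furan-2(5H)-one, via Z-hydroxy dienoate 17 (not isolated)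
Conditions: H2 (1 atm), Lindlar Pd, quinoline, EtOAc, rt; then PPTS (cat.), CH2Cl2, rt
Reagents that add atoms: none
Why: Lindlar cis-semihydrogenation places the ester and the carbinol on the same side so the Z-γ-hydroxy enoate lactonises; C8 is not touched and the E-propenyl group survives.

Step 9
Reactants: 13 3-{(1S)-1-hydroxy-4-[(TBS-oxy)methyl]pent-4-en-1-yl}furan-2(5H)-one; 18 (5R)-5-[(1E)-prop-1-en-1-yl]furan-2(5H)-one
Product: 22 (3R,4S,5R)-3-[(dimethylamino)methyl]-4-[(2R)-4-{(1S)-1-hydroxy-4-[(TBS-oxy)methyl]pent-4-en-1-yl}-5-oxo-2,5-dihydrofuran-2-yl]-5-[(1E)-prop-1-en-1-yl]oxolan-2-one, via bis-TMS silyloxyfuran 19 (not isolated), via silyl ketene acetal 20 (not isolated), via O-TMS Mannich base 21 (not isolated)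
Conditions: TMSOTf (2.2 equiv), Et3N (2.5 equiv), CH2Cl2, 0 °C; pentane, filter, concentrate; 18 (1.2 equiv), TMSOTf (0.3 equiv), CH2Cl2, −78 °C; CH2=NMe2+ I−, −78 → 0 °C; citric acid, MeOH; aq. NaHCO3
Reagents that add atoms: N,N-dimethylmethylideneammonium iodide (Eschenmoser's salt), C=[N+](C)C.[I-]
Why: Vinylogous Mukaiyama–Michael addition with Mannich trapping: the aromatic 2-silyloxyfuran attacks the β-carbon of 18 through its C5, anti to the propenyl group (sets C7 as S) and in an endo, Diels–Alder-like orientation with the lactone carbonyl under the furan ring (expected to set C6 as R), and the resulting silyl ketene acetal is aminomethylated at C11 trans to the new substituent.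

Step 10
Reactants: 22 Mannich base (3R,4S,5R)-3-[(dimethylamino)methyl] bis-lactone
Product: 24 (4S,5R)-4-[(2R)-4-{(1S)-1-hydroxy-4-[(TBS-oxy)methyl]pent-4-en-1-yl}-5-oxo-2,5-dihydrofuran-2-yl]-3-methylidene-5-[(1E)-prop-1-en-1-yl]oxolan-2-one, via trimethylammonium iodide 23 (not isolated)
Conditions: MeI (10 equiv), CH2Cl2–MeOH, rt; then sat. aq. NaHCO3, CH2Cl2, rt
Reagents that add atoms: none
Why: Exhaustive N-methylation followed by mild-base E1cB (Hofmann-type) elimination gives the α-methylene lactone; the C11 stereocentre disappears and C6, C7, C8 are not affected by bicarbonate.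

Step 11
Reactants: 24 α-methylene bis-lactone alcohol
Product: 25 (1S)-1-{(5R)-5-[(2R,3S)-4-methylidene-5-oxo-2-[(1E)-prop-1-en-1-yl]oxolan-3-yl]-2-oxo-2,5-dihydrofuran-3-yl}-4-[(TBS-oxy)methyl]pent-4-en-1-yl 2-methylpropanoate
Conditions: i-PrCOCl, pyridine, DMAP (cat.), CH2Cl2, 0 °C
Reagents that add atoms: 2-methylpropanoyl chloride, CC(C)C(Cl)=O
Why: O-Acylation of the secondary allylic alcohol with retention at C3.

Step 12
Reactants: 25 seco diene isobutyrate
Product: 26 (3S,4Z,6R,7S,8R,9E)-3-(2-methylpropanoyloxy)-14-(TBS-oxy)germacra-4,9,11(13)-triene-12,8:15,6-diolide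
Conditions: Hoveyda–Grubbs II (15 mol%), 1,4-benzoquinone (20 mol%), toluene (1 mM), 90 °C, Ar sparge
Reagents that add atoms: none
Why: Ring-closing metathesis between the propenyl group and the 1,1-disubstituted alkene with loss of propene; the ten-membered ring favours the ring-cis trisubstituted alkene (9E by CIP because CH2O outranks the ring CH2), and the electron-poor butenolide and acrylate alkenes do not compete.

Step 13
Reactants: 26 14-O-TBS macrocycle
Product: 27 (3S,4Z,6R,7S,8R,9E)-14-hydroxy-3-(2-methylpropanoyloxy)germacra-4,9,11(13)-triene-12,8:15,6-diolide (CNP0322767.4)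
Conditions: HF·pyridine, THF–pyridine, 0 °C → rt
Reagents that add atoms: none
Why: Buffered fluoride cleavage of the primary allylic silyl ether, non-basic so that the α-methylene lactone, the butenolide and the allylic isobutyrate survive.

## Compound list

1 | 2-methylidenepropane-1,3-diol | C=C(CO)CO | starting material
2 | sodium 2-(hydroxymethyl)prop-2-en-1-olate | [Na+].[O-]CC(=C)CO | intermediate
3 | 2-[(TBS-oxy)methyl]prop-2-en-1-ol | C=C(CO)CO[Si](C)(C)C(C)(C)C | intermediate
4 | {[2-(bromomethyl)prop-2-en-1-yl]oxy}(tert-butyl)dimethylsilane | C=C(CBr)CO[Si](C)(C)C(C)(C)C | intermediate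
5 | furan-3-carboxylic acid (3-furoic acid) | OC(=O)c1ccoc1 | starting material
6 | dilithium 1-(furan-3-yl)ethane-1,1-diolate | [Li+].[Li+].CC([O-])([O-])c1ccoc1 | intermediate
7 | 1-(furan-3-yl)ethan-1-one | CC(=O)c1ccoc1 | intermediate
8 | lithium 1-(furan-3-yl)ethen-1-olate | [Li+].C=C([O-])c1ccoc1 | intermediate
9 | 1-(furan-3-yl)-4-[(TBS-oxy)methyl]pent-4-en-1-one | C=C(CCC(=O)c1ccoc1)CO[Si](C)(C)C(C)(C)C | intermediate
10 | (1S)-1-(furan-3-yl)-4-[(TBS-oxy)methyl]pent-4-en-1-ol | C=C(CC[C@H](O)c1ccoc1)CO[Si](C)(C)C(C)(C)C | intermediate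
11 | dilithio derivative of 10 (lithium alkoxide, lithium at furan C2) | C=C(CC[C@H](O[Li])c1ccoc1[Li])CO[Si](C)(C)C(C)(C)C | intermediate
12 | dilithium salt of the furan-2-yl trimethoxyborate of the alkoxide of 10 | [Li+].[Li+].C=C(CC[C@H]([O-])c1ccoc1[B-](OC)(OC)OC)CO[Si](C)(C)C(C)(C)C | intermediate
13 | 3-{(1S)-1-hydroxy-4-[(TBS-oxy)methyl]pent-4-en-1-yl}furan-2(5H)-one | C=C(CC[C@H](O)C1=CCOC1=O)CO[Si](C)(C)C(C)(C)C | intermediate
14 | (2E)-but-2-enal (crotonaldehyde) | C/C=C/C=O | starting material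
15 | methyl prop-2-ynoate (methyl propiolate) | C#CC(=O)OC | starting material
16 | methyl (4R,5E)-4-hydroxyhept-5-en-2-ynoate | C/C=C/[C@@H](O)C#CC(=O)OC | intermediate
17 | methyl (2Z,4R,5E)-4-hydroxyhepta-2,5-dienoate | C/C=C/[C@@H](O)/C=C\C(=O)OC | intermediate
18 | (5R)-5-[(1E)-prop-1-en-1-yl]furan-2(5H)-one | C/C=C/[C@H]1OC(=O)C=C1 | intermediate
19 | 2-(TMS-oxy)-3-{(1S)-1-(TMS-oxy)-4-[(TBS-oxy)methyl]pent-4-en-1-yl}furan | C=C(CC[C@H](O[Si](C)(C)C)c1ccoc1O[Si](C)(C)C)CO[Si](C)(C)C(C)(C)C | intermediate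
20 | (5R)-5-{(2R,3S)-2-[(1E)-prop-1-en-1-yl]-5-(TMS-oxy)-2,3-dihydrofuran-3-yl}-3-{(1S)-1-(TMS-oxy)-4-[(TBS-oxy)methyl]pent-4-en-1-yl}furan-2(5H)-one | C[Si](C)(C)OC1=C[C@H]([C@@H]2OC(=O)C(=C2)[C@@H](O[Si](C)(C)C)CCC(=C)CO[Si](C)(C)C(C)(C)C)[C@@H](/C=C/C)O1 | intermediate
21 | (3R,4S,5R)-3-[(dimethylamino)methyl]-4-[(2R)-5-oxo-4-{(1S)-1-(TMS-oxy)-4-[(TBS-oxy)methyl]pent-4-en-1-yl}-2,5-dihydrofuran-2-yl]-5-[(1E)-prop-1-en-1-yl]oxolan-2-one | CN(C)C[C@@H]1C(=O)O[C@H](/C=C/C)[C@H]1[C@@H]2OC(=O)C(=C2)[C@@H](O[Si](C)(C)C)CCC(=C)CO[Si](C)(C)C(C)(C)C | intermediate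
22 | (3R,4S,5R)-3-[(dimethylamino)methyl]-4-[(2R)-4-{(1S)-1-hydroxy-4-[(TBS-oxy)methyl]pent-4-en-1-yl}-5-oxo-2,5-dihydrofuran-2-yl]-5-[(1E)-prop-1-en-1-yl]oxolan-2-one | CN(C)C[C@@H]1C(=O)O[C@H](/C=C/C)[C@H]1[C@@H]2OC(=O)C(=C2)[C@@H](O)CCC(=C)CO[Si](C)(C)C(C)(C)C | intermediate
23 | N-methyl quaternary ammonium iodide of 22 (CH2NMe3+ I− at C11) | [I-].C[N+](C)(C)C[C@@H]1C(=O)O[C@H](/C=C/C)[C@H]1[C@@H]2OC(=O)C(=C2)[C@@H](O)CCC(=C)CO[Si](C)(C)C(C)(C)C | intermediate
24 | (4S,5R)-4-[(2R)-4-{(1S)-1-hydroxy-4-[(TBS-oxy)methyl]pent-4-en-1-yl}-5-oxo-2,5-dihydrofuran-2-yl]-3-methylidene-5-[(1E)-prop-1-en-1-yl]oxolan-2-one | C=C1C(=O)O[C@H](/C=C/C)[C@H]1[C@@H]2OC(=O)C(=C2)[C@@H](O)CCC(=C)CO[Si](C)(C)C(C)(C)C | intermediate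
25 | (1S)-1-{(5R)-5-[(2R,3S)-4-methylidene-5-oxo-2-[(1E)-prop-1-en-1-yl]oxolan-3-yl]-2-oxo-2,5-dihydrofuran-3-yl}-4-[(TBS-oxy)methyl]pent-4-en-1-yl 2-methylpropanoate | C=C1C(=O)O[C@H](/C=C/C)[C@H]1[C@@H]2OC(=O)C(=C2)[C@@H](OC(=O)C(C)C)CCC(=C)CO[Si](C)(C)C(C)(C)C | intermediate
26 | (3S,4Z,6R,7S,8R,9E)-3-(2-methylpropanoyloxy)-14-(TBS-oxy)germacra-4,9,11(13)-triene-12,8:15,6-diolide | C=C1C(=O)O[C@@H]2/C=C(/CO[Si](C)(C)C(C)(C)C)CC[C@H](OC(=O)C(C)C)C3=C[C@@H](OC3=O)[C@@H]12 | intermediate
27 | (3S,4Z,6R,7S,8R,9E)-14-hydroxy-3-(2-methylpropanoyloxy)germacra-4,9,11(13)-triene-12,8:15,6-diolide (CNP0322767.4) | C=C1C(=O)O[C@@H]2/C=C(/CO)CC[C@H](OC(=O)C(C)C)C3=C[C@@H](OC3=O)[C@@H]12 | target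

## Step count and risks

Total steps: 13. Longest linear sequence: 10 (steps 1, 2, 4, 5, 6, 9, 10, 11, 12, 13).

**Step 9 (vinylogous Mukaiyama–Michael addition and Mannich trapping).** The risks are the face selectivity at C6 (the endo preference is an expectation and the bulky C3 substituent next to the silyloxy group may erode it), ionisation of the C3 silyl ether next to the electron-rich furan, and the modest electrophilicity of 18. The fallback sets out from 18 and turns the conjugate addition into an allylic substitution. Morita–Baylis–Hillman hydroxymethylation of 18 (aq. CH2O, PBu3, THF–H2O) gives (5R)-3-(hydroxymethyl)-5-[(1E)-prop-1-en-1-yl]furan-2(5H)-one F1. Appel bromination (CBr4, PPh3) gives (5R)-3-(bromomethyl)-5-[(1E)-prop-1-en-1-yl]furan-2(5H)-one F2. A tertiary amine catalyst (DABCO or, when the C6 face needs catalyst control, β-isocupreidine or α-isocupreine, with the pseudoenantiomer chosen to set C6 as R) first displaces the bromide and is then displaced in SN2′ fashion by silyloxyfuran 19 at C7, anti to the propenyl group. The exocyclic methylene is formed in the same event, and acidic work-up removes the TMS ether. This comes back to the route at 24 and replaces steps 9 and 10.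

**Step 12 (ring-closing metathesis).** The risks are the strain of the butenolide-bridged ten-membered ring, oligomerisation, and interference of the exocyclic acrylate with the catalyst. The fallback sets out from 22 and closes the carbocycle before the exocyclic methylene exists. Acylation of 22 (i-PrCOCl, pyridine) gives the C3 O-isobutyryl derivative of Mannich base 22 F3. Ring-closing metathesis of F3 in the presence of one equivalent of camphorsulfonic acid (Hoveyda–Grubbs II, toluene, 80 °C) gives the macrocyclic amino lactone, the (11R)-11,13-dihydro-13-(dimethylamino) derivative of 26 F4, in which C11 is sp3 and the lactone is more flexible. MeI converts F4 into the N-methyl quaternary ammonium iodide of F4 F5, and aqueous NaHCO3 eliminates trimethylamine. This comes back to the route at 26.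

**Step 6 (C2 oxygenation of the furan).** The risks are competing lithiation at C5 and retro-aldol loss of the side chain at the hydroxyfuran stage. The fallback sets out from 10 and replaces directed deprotonation by halogen–metal exchange. NBS (DMF, −20 °C) brominates the furan at C2, the ring position activated by the neighbouring alkyl group, and gives (1S)-1-(2-bromofuran-3-yl)-4-[(TBS-oxy)methyl]pent-4-en-1-ol F6. n-BuLi (2.1 equiv, THF, −78 °C) deprotonates the hydroxyl and exchanges bromine for lithium regiospecifically. This comes back to the route at dianion 11, which is borylated and oxidised as in step 6.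

## Further compounds

F1 | step 9 | (5R)-3-(hydroxymethyl)-5-[(1E)-prop-1-en-1-yl]furan-2(5H)-one | C/C=C/[C@H]1OC(=O)C(CO)=C1
F2 | step 9 | (5R)-3-(bromomethyl)-5-[(1E)-prop-1-en-1-yl]furan-2(5H)-one | C/C=C/[C@H]1OC(=O)C(CBr)=C1
F3 | step 12 | C3 O-isobutyryl derivative of Mannich base 22 | CN(C)C[C@@H]1C(=O)O[C@H](/C=C/C)[C@H]1[C@@H]2OC(=O)C(=C2)[C@@H](OC(=O)C(C)C)CCC(=C)CO[Si](C)(C)C(C)(C)C
F4 | step 12 | (11R)-11,13-dihydro-13-(dimethylamino) derivative of 26 | CN(C)C[C@@H]1C(=O)O[C@@H]2/C=C(/CO[Si](C)(C)C(C)(C)C)CC[C@H](OC(=O)C(C)C)C3=C[C@@H](OC3=O)[C@@H]12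
F5 | step 12 | N-methyl quaternary ammonium iodide of F4 | [I-].C[N+](C)(C)C[C@@H]1C(=O)O[C@@H]2/C=C(/CO[Si](C)(C)C(C)(C)C)CC[C@H](OC(=O)C(C)C)C3=C[C@@H](OC3=O)[C@@H]12
F6 | step 6 | (1S)-1-(2-bromofuran-3-yl)-4-[(TBS-oxy)methyl]pent-4-en-1-ol | C=C(CC[C@H](O)c1ccoc1Br)CO[Si](C)(C)C(C)(C)C
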